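**Plan**
The retrosynthesis first removes the C2 methoxy group (C2–O bond, back through an aryl bromide to the C2–H phenol). It then opens the benzene ring across C4–C5, C6–C1 and C1–C2 into a methoxy(vinyl)carbene ligand, one CO ligand and 1-tricosyne.
The enabling feature is the ring pattern: the free hydroxyl at C1 and the methoxy at C4 are para, and the C21 chain at C6 sits ortho to the hydroxyl. A carbene–alkyne–CO benzannulation delivers exactly this arrangement with the two para oxygens already differentiated.
Forward, the alkyne is made from 1-docosanol (oxidation, one-carbon homologation) and the carbene complex from Cr(CO)6 and a vinyl Grignard reagent.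
The only ring is then built in one step at chromium with the chain already in place, and the last methoxy group is introduced ortho to the hydroxyl by bromination and copper-catalysed methoxylation.
The target has no stereocentre, so only regiochemistry has to be controlled.

Key step: step 4

Remark: the vinylcarbene complex is assumed to be used at once as a cold solution, since unsubstituted vinylcarbene complexes polymerize on storage.

**Step 1**
Reactants: 1 chromium hexacarbonyl Cr(CO)6; 2 vinylmagnesium bromide
Product: 4 pentacarbonyl[methoxy(vinyl)carbene]chromium, via bromomagnesium acylchromate 3 (not isolated)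
Conditions: Cr(CO)6 (1.2 equiv), CH2=CHMgBr added slowly, THF, 0 °C → rt; solvent removed; Me3OBF4, CH2Cl2/H2O, 0 °C; quick SiO2 filtration (pentane), kept in solution at −20 °C
Reagents that add atoms: trimethyloxonium tetrafluoroborate, C[O+](C)C.F[B-](F)(F)F
Why: Fischer carbene synthesis, in which the vinyl carbanion adds to a carbonyl ligand of zerovalent chromium to give the acylmetalate and the Meerwein salt then methylates its hard oxygen.

**Step 2**
Reactants: 5 1-docosanol
Product: 6 docosanal
Conditions: TEMPO (10 mol%), PhI(OAc)2 (1.1 equiv), CH2Cl2, 30 °C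
Reagents that add atoms: none
Why: TEMPO-catalysed (oxoammonium) oxidation of a primary alcohol, which in an anhydrous medium should stop cleanly at the aldehyde and keeps the waxy substrate in solution.

**Step 3**
Reactants: 6 docosanal
Product: 7 1-tricosyne
Conditions: dimethyl (1-diazo-2-oxopropyl)phosphonate, K2CO3, MeOH/THF (1:1), rt
Reagents that add atoms: Ohira–Bestmann reagent, CC(=O)C(=[N+]=[N-])P(=O)(OC)OC
Why: Seyferth–Gilbert homologation in the Ohira–Bestmann form, in which the diazomethylphosphonate anion made in situ olefinates the aldehyde and the diazoalkene loses N2 with a 1,2-hydrogen shift to the terminal alkyne under base mild enough for an enolizable aldehyde.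

**Step 4**
Reactants: 4 pentacarbonyl[methoxy(vinyl)carbene]chromium; 7 1-tricosyne
Product: 9 2-heneicosyl-4-methoxyphenol, via arene tricarbonylchromium complex 8 (not isolated)
Conditions: 4 (1.3 equiv), THF (0.05 M), 50 °C, Ar; then air, Et2O, rt, daylight
Reagents that add atoms: none
Why: Thermal loss of one CO ligand from the zerovalent chromium centre of 4 frees a site for the alkyne, which inserts into the Cr=C bond (forming C4–C5) to give a vinylogous carbene; migratory insertion of CO (forming C6–C1) gives a chromium-bound dienylketene that closes and tautomerizes to the phenol held on Cr(CO)3 as 8, and air then strips the metal. The closest known reaction type is the Dötz benzannulation of alkenyl(alkoxy)carbene complexes of chromium with terminal alkynes to give 4-alkoxyphenols. The single six-membered ring closes by thermal 6π-electrocyclization of the dienylketene between the ketene carbon and the terminal vinyl carbon (C1–C2), followed by enolization. No stereocentre is created. The step needs regioselective alkyne insertion, and this is secured sterically: the unsubstituted alkyne terminus bonds to the carbene carbon, so the C21 chain ends up beside the CO-derived carbon, ortho to the hydroxyl. Phenol formation over cyclobutenone or furan by-products is favoured by the alkenyl (not aryl) carbene, by chromium and by THF, and the para oxygens emerge differentiated because the methoxy comes from the carbene and the hydroxyl from CO.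

**Step 5**
Reactants: 9 2-heneicosyl-4-methoxyphenol
Product: 10 2-bromo-6-heneicosyl-4-methoxyphenol
Conditions: NBS (1.0 equiv), i-Pr2NH (10 mol%), dry CH2Cl2, 0 °C, dark
Reagents that add atoms: N-bromosuccinimide, O=C1CCC(=O)N1Br
Why: Electrophilic aromatic bromination (amine-catalysed ortho-bromination of phenols with NBS), in which the hydroxyl is the strongest director, its para position is blocked by the methoxy group and one ortho position by the chain, so bromine should enter the remaining ortho carbon.

**Step 6**
Reactants: 10 2-bromo-6-heneicosyl-4-methoxyphenol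
Product: 11 6-heneicosyl-2,4-dimethoxyphenol
Conditions: NaOMe (5 equiv, 25% in MeOH), CuI (15 mol%), DMF, 110 °C, Ar; then aq. HCl
Reagents that add atoms: sodium methoxide, [Na+].[O-]C
Why: Ullmann-type copper-catalysed methoxylation of an aryl bromide, long established for ortho-bromophenols, in which methoxide replaces bromide at monovalent copper while the phenoxide is tolerated and the aryl methyl ether and the alkyl chain are inert.

**Compound list**
1 | chromium hexacarbonyl, Cr(CO)6 | O=C=[Cr](=C=O)(=C=O)(=C=O)(=C=O)=C=O | starting material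
2 | vinylmagnesium bromide | C=C[Mg]Br | starting material
3 | bromomagnesium pentacarbonyl(acryloyl)chromate (acylmetalate, Cr–C(OMgBr)–CH=CH2) | C=CC(O[Mg]Br)=[Cr](=C=O)(=C=O)(=C=O)(=C=O)=C=O | intermediate
4 | pentacarbonyl[methoxy(vinyl)carbene]chromium | C=CC(OC)=[Cr](=C=O)(=C=O)(=C=O)(=C=O)=C=O | intermediate
5 | 1-docosanol | CCCCCCCCCCCCCCCCCCCCCCO | starting material
6 | docosanal | CCCCCCCCCCCCCCCCCCCCCC=O | intermediate
7 | 1-tricosyne | C#CCCCCCCCCCCCCCCCCCCCCC | intermediate
8 | tricarbonyl(η6-2-heneicosyl-4-methoxyphenol)chromium (arene, three CO and Cr written as separate parts) | CCCCCCCCCCCCCCCCCCCCCc1cc(OC)ccc1O.[C-]#[O+].[C-]#[O+].[C-]#[O+].[Cr] | intermediate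
9 | 2-heneicosyl-4-methoxyphenol | CCCCCCCCCCCCCCCCCCCCCc1cc(OC)ccc1O | intermediate
10 | 2-bromo-6-heneicosyl-4-methoxyphenol | CCCCCCCCCCCCCCCCCCCCCc1cc(OC)cc(Br)c1O | intermediate
11 | 6-heneicosyl-2,4-dimethoxyphenol | CCCCCCCCCCCCCCCCCCCCCc1cc(OC)cc(OC)c1O | target

**Step count**
Total steps: 6. Longest linear sequence: 5 steps (1-docosanol → 6 → 7 → 9 → 10 → 11; step 1 is a one-step side branch).

**Steps most likely to fail**

1. Step 4 (key step). The terminal alkyne may oligomerize at chromium, a second alkyne may insert, or the unhindered vinylcarbene ligand may decay thermally before CO loss and alkyne uptake. The fallback exchanges the roles of the partners, so that the chain is carried by the carbene and the alkyne is small. It sets out from docosanal 6 and Cr(CO)6 1. Takai iodo-olefination of 6 (CHI3, CrCl2, THF, 0 °C) would give (E)-1-iodotricos-1-ene F1. Iodine–lithium exchange (t-BuLi, Et2O, −78 °C) would give (E)-tricos-1-enyllithium F2, which on addition to 1 would form lithium pentacarbonyl[(E)-tetracos-2-enoyl]chromate F3. Methylation with Me3OBF4 would give pentacarbonyl[(E)-1-methoxytetracos-2-enylidene]chromium F4, a β-substituted alkenylcarbene of the sturdiest class for this annulation. Heating F4 with ethynyltrimethylsilane as an acetylene surrogate (THF, 50 °C) should give tricarbonyl[η6-2-heneicosyl-4-methoxy-6-(trimethylsilyl)phenol]chromium F5 and, after exposure to air, 2-heneicosyl-4-methoxy-6-(trimethylsilyl)phenol F6. Ipso-protodesilylation (CF3CO2H, CH2Cl2, rt) would return to the route at 9. Both alkyne carbons end up bearing hydrogen, so the orientation of the silylalkyne is immaterial.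

2. Step 1. The Grignard reagent may add sluggishly to the carbonyl ligand, and the unsubstituted vinyl group of the complex may polymerize or suffer conjugate addition during methylation and concentration. The fallback uses a β-silyl-blocked vinylcarbene and sets out from 1. (E)-2-(Trimethylsilyl)vinyllithium F7 (from (E)-(2-bromovinyl)trimethylsilane and t-BuLi, Et2O, −78 °C) would add to 1 to give lithium pentacarbonyl[(E)-3-(trimethylsilyl)acryloyl]chromate F8. Methylation with Me3OBF4 would give pentacarbonyl[methoxy((E)-2-(trimethylsilyl)vinyl)carbene]chromium F9, a storable complex whose β-carbon is shielded. Benzannulation of F9 with 1-tricosyne 7 (THF, 50 °C) is expected to proceed with 1,3-migration of silicon from carbon to oxygen in the cyclohexadienone. This would give tricarbonyl[η6-trimethyl(2-heneicosyl-4-methoxyphenoxy)silane]chromium F10 and, after air, trimethyl(2-heneicosyl-4-methoxyphenoxy)silane F11. K2CO3 in MeOH would cleave the silyl ether and rejoin the route at 9.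

3. Step 6. The hot basic copper medium may cause reductive loss of bromine and oxidative degradation of the electron-rich phenoxide, leaving the C–O coupling incomplete. The fallback introduces the oxygen by oxidation of a C–B bond and sets out from 10. O-Benzylation (BnBr, K2CO3, DMF) would give 2-(benzyloxy)-1-bromo-3-heneicosyl-5-methoxybenzene F12. Bromine–lithium exchange (n-BuLi, THF, −78 °C) would give [2-(benzyloxy)-3-heneicosyl-5-methoxyphenyl]lithium F13, and B(OMe)3 would convert it to dimethyl [2-(benzyloxy)-3-heneicosyl-5-methoxyphenyl]boronate F14. Oxidation in the same flask (H2O2, NaOH) would give 2-(benzyloxy)-3-heneicosyl-5-methoxyphenol F15. Methylation (MeI, K2CO3, acetone) would give 2-(benzyloxy)-1-heneicosyl-3,5-dimethoxybenzene F16, and hydrogenolysis (H2, Pd on carbon, EtOAc) would deliver the target 11.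

**Further compounds**
F1 | step 4 | (E)-1-iodotricos-1-ene | I/C=C/CCCCCCCCCCCCCCCCCCCCC
F2 | step 4 | (E)-tricos-1-enyllithium | [Li]/C=C/CCCCCCCCCCCCCCCCCCCCC
F3 | step 4 | lithium pentacarbonyl[(E)-tetracos-2-enoyl]chromate | CCCCCCCCCCCCCCCCCCCCC/C=C/C(O[Li])=[Cr](=C=O)(=C=O)(=C=O)(=C=O)=C=O
F4 | step 4 | pentacarbonyl[(E)-1-methoxytetracos-2-enylidene]chromium | CCCCCCCCCCCCCCCCCCCCC/C=C/C(OC)=[Cr](=C=O)(=C=O)(=C=O)(=C=O)=C=O
F5 | step 4 | tricarbonyl[η6-2-heneicosyl-4-methoxy-6-(trimethylsilyl)phenol]chromium | CCCCCCCCCCCCCCCCCCCCCc1cc(OC)cc([Si](C)(C)C)c1O.[C-]#[O+].[C-]#[O+].[C-]#[O+].[Cr]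
F6 | step 4 | 2-heneicosyl-4-methoxy-6-(trimethylsilyl)phenol | CCCCCCCCCCCCCCCCCCCCCc1cc(OC)cc([Si](C)(C)C)c1O
F7 | step 1 | (E)-2-(trimethylsilyl)vinyllithium | [Li]/C=C/[Si](C)(C)C
F8 | step 1 | lithium pentacarbonyl[(E)-3-(trimethylsilyl)acryloyl]chromate | C[Si](C)(C)/C=C/C(O[Li])=[Cr](=C=O)(=C=O)(=C=O)(=C=O)=C=O
F9 | step 1 | pentacarbonyl[methoxy((E)-2-(trimethylsilyl)vinyl)carbene]chromium | C[Si](C)(C)/C=C/C(OC)=[Cr](=C=O)(=C=O)(=C=O)(=C=O)=C=O
F10 | step 1 | tricarbonyl[η6-trimethyl(2-heneicosyl-4-methoxyphenoxy)silane]chromium | CCCCCCCCCCCCCCCCCCCCCc1cc(OC)ccc1O[Si](C)(C)C.[C-]#[O+].[C-]#[O+].[C-]#[O+].[Cr]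
F11 | step 1 | trimethyl(2-heneicosyl-4-methoxyphenoxy)silane | CCCCCCCCCCCCCCCCCCCCCc1cc(OC)ccc1O[Si](C)(C)C
F12 | step 6 | 2-(benzyloxy)-1-bromo-3-heneicosyl-5-methoxybenzene | CCCCCCCCCCCCCCCCCCCCCc1cc(OC)cc(Br)c1OCc1ccccc1
F13 | step 6 | [2-(benzyloxy)-3-heneicosyl-5-methoxyphenyl]lithium | CCCCCCCCCCCCCCCCCCCCCc1cc(OC)cc([Li])c1OCc1ccccc1
F14 | step 6 | dimethyl [2-(benzyloxy)-3-heneicosyl-5-methoxyphenyl]boronate | CCCCCCCCCCCCCCCCCCCCCc1cc(OC)cc(B(OC)OC)c1OCc1ccccc1
F15 | step 6 | 2-(benzyloxy)-3-heneicosyl-5-methoxyphenol | CCCCCCCCCCCCCCCCCCCCCc1cc(OC)cc(O)c1OCc1ccccc1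
F16 | step 6 | 2-(benzyloxy)-1-heneicosyl-3,5-dimethoxybenzene | CCCCCCCCCCCCCCCCCCCCCc1cc(OC)cc(OC)c1OCc1ccccc1
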